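**Retrosynthetic overview**

1. Target 22 ⇐ keto hydroxy acid 20 (C8 methylenation and O3 acetylation come last) ⇐ bridged silyl ketal 19; the side-chain diene comes from a nitrile via aldehyde, alkyne and ene–yne metathesis with ethene.
2. Key disconnection: C5–C10 and C8–C9 together, by intramolecular [4+2] cycloaddition of the cyclic vinylketene silyl acetal of lactone 13 (diene C8=C7–C6=C5) onto the tethered E alkene C9=C10, activated through C11=C12 by a nitrile. Rings A and B form in this one step.
3. Enabling feature: in the cis-fused decalin the oxygen on C3 and C8 lie on the same face, so O3 can carry C8 as a lactone carbonyl (seven-membered ring O3–C8–C7–C6–C5–C4–C3). This temporary ring holds the diene s-cis with C4 inside, forces the cis A/B fusion, relays C3 to C5, C10 and C9, and delivers C8 at the ketone level.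
4. Lactone 13 ⇐ ring-closing metathesis of an acrylate with the allyl group on C4; C3 from an Evans aldol, quaternary C4 from a Fráter–Seebach allylation; C1, C2, C3, C9, C10, C11 and C20 from geranyl acetate (E alkene kept).
5. Ring order: temporary lactone (step 8), then rings A and B at once (step 9), then the lactone bridge is opened (step 14).

Key step: step 9

Remark: read from the SMILES, the target is (3R,4R,5S,9S,10R), a cis-fused decalin: H-5, CH3-10, the C9 side chain and the C4 carboxyl are on one face (β), the 3-acetoxy and C4 methyl on the other (α). Labdane numbering (C1–C20, O3 = oxygen on C3) is used throughout.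

**Route**

Step 1
Reactants: 1 geranyl acetate
Product: 2 6,7-epoxygeranyl acetate (racemic at the oxirane CH)
Conditions: mCPBA, NaHCO3, CH2Cl2, 0 °C
Reagents that add atoms: mCPBA, O=C(OO)c1cccc(Cl)c1
Why: Prilezhaev epoxidation should take the more electron-rich 6,7-alkene, the 2,3-alkene being deactivated by the allylic acetate; the new stereocentre is racemic and is destroyed in step 2.

Step 2
Reactants: 2 6,7-epoxygeranyl acetate
Product: 3 (2E)-3-methyl-6-oxohex-2-en-1-yl acetate
Conditions: H5IO6, THF/H2O, 0 °C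
Reagents that add atoms: none
Why: Acid-promoted epoxide hydrolysis and periodate (Malaprade) cleavage of the diol should give the aldehyde (future C3) and leave the E alkene (future C9=C10) untouched.

Step 3
Reactants: 3 (2E)-3-methyl-6-oxohex-2-en-1-yl acetate; 4 (4S)-4-benzyl-3-propanoyl-1,3-oxazolidin-2-one
Product: 6 (4S)-4-benzyl-3-[(2S,3R,6E)-8-acetoxy-3-hydroxy-2,6-dimethyloct-6-enoyl]-1,3-oxazolidin-2-one, via Z-boron enolate 5 (not isolated)
Conditions: Bu2BOTf, i-Pr2NEt, CH2Cl2, 0 °C; then 3, −78 → 0 °C; pH 7 buffer, MeOH, H2O2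
Reagents that add atoms: none
Why: Evans syn-aldol reaction: the Z boron enolate reacts through a Zimmerman–Traxler chair whose face is set by the (4S)-benzyl group, which should give the 3R carbinol (future C3); the adjacent methine is re-set in step 5.

Step 4
Reactants: 6 aldol adduct
Product: 7 2-(trimethylsilyl)ethyl (2S,3R,6E)-3,8-dihydroxy-2,6-dimethyloct-6-enoate
Conditions: Me3SiCH2CH2OH, n-BuLi, THF, 0 °C; then 6, 0 °C; NH4Cl (aq)
Reagents that add atoms: 2-(trimethylsilyl)ethanol (as its lithium alkoxide), C[Si](C)(C)CCO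
Why: Alkoxide transacylation at the exocyclic imide carbonyl (as in lithium benzyloxide cleavage) should give the fluoride-labile ester, and the same alkoxide removes the allylic acetate; no stereocentre is touched.

Step 5
Reactants: 7 2-(trimethylsilyl)ethyl (2S,3R,6E)-3,8-dihydroxy-2,6-dimethyloct-6-enoate
Product: 9 2-(trimethylsilyl)ethyl (2R,3R,6E)-3,8-dihydroxy-2,6-dimethyl-2-(prop-2-en-1-yl)oct-6-enoate, via trilithium alkoxide-enolate 8 (not isolated)
Conditions: LiN(i-Pr)2 (3.3 equiv), THF, −78 → −20 °C; allyl bromide, −78 → −20 °C; NH4Cl (aq)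
Reagents that add atoms: allyl bromide, C=CCBr
Why: Fráter–Seebach alkylation: in the lithium-chelated alkoxide–enolate the electrophile enters on the face opposite to the substituent of the carbinol carbon, so allyl ends anti and the resident methyl syn to the hydroxyl, which should set the quaternary C4 as R; the remote lithium alkoxide, like the chelated one, is not alkylated at this temperature.

Step 6
Reactants: 9 allylated diol ester
Product: 11 2-(trimethylsilyl)ethyl (2R,3R,6E,8E)-9-cyano-3-hydroxy-2,6-dimethyl-2-(prop-2-en-1-yl)nona-6,8-dienoate, via enal 10 (not isolated)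
Conditions: MnO2, Ph3P=CHCN, CH2Cl2, rt
Reagents that add atoms: (triphenylphosphoranylidene)acetonitrile, N#CC=P(c1ccccc1)(c1ccccc1)c1ccccc1
Why: Tandem oxidation–Wittig reaction: MnO2 oxidises only the allylic primary alcohol and the stabilised ylide traps the enal, installing the vinylogous nitrile activator; the geometry of the new C11=C12 bond does not matter because it is hydrogenated in step 10.

Step 7
Reactants: 11 hydroxy dienenitrile
Product: 12 2-(trimethylsilyl)ethyl (2R,3R,6E,8E)-9-cyano-2,6-dimethyl-3-(prop-2-enoyloxy)-2-(prop-2-en-1-yl)nona-6,8-dienoate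
Conditions: acryloyl chloride, i-Pr2NEt, DMAP (cat.), CH2Cl2, 0 °C → rt
Reagents that add atoms: acryloyl chloride, C=CC(=O)Cl
Why: DMAP-catalysed acylation of the only remaining hydroxyl (O3) attaches C7 and C8, with C8 at the carboxyl level.

Step 8
Reactants: 12 acrylate
Product: 13 2-(trimethylsilyl)ethyl (6R,7R)-7-[(3E,5E)-6-cyano-3-methylhexa-3,5-dien-1-yl]-6-methyl-2-oxo-2,5,6,7-tetrahydrooxepine-6-carboxylate
Conditions: second-generation Grubbs catalyst (5 mol %), toluene (0.002 M), 80 °C
Reagents that add atoms: none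
Why: Ring-closing metathesis between the two terminal alkenes (acrylate and C4 allyl), helped by the quaternary C4 (Thorpe–Ingold effect), should close the seven-membered α,β-unsaturated lactone with a necessarily cis C6=C7 bond; the trisubstituted and nitrile-conjugated alkenes are much less reactive.

Step 9
Reactants: 13 lactone
Product: 15 bridged silyl ketal cycloadduct (rings A and B cis-fused; C6=C7; O3 bonded to C8; 8-OTBS; 9β-[(E)-2-cyanoethenyl]), via silyl ketene acetal 14 (not isolated)
Conditions: TBSOTf, Et3N, CH2Cl2, −78 → 0 °C; then toluene, 100 °C, sealed tube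
Reagents that add atoms: tert-butyldimethylsilyl triflate, CC(C)(C)[Si](C)(C)OS(=O)(=O)C(F)(F)F
Why: Proposed new method: TBSOTf silylates the lactone carbonyl and Et3N removes a C5 proton to give the cyclic 1-alkoxy-1-silyloxydiene 14 (C8=C7–C6=C5); on heating, its nucleophilic terminus C5 bonds to the δ-carbon C10 of the dienenitrile while C9 closes onto the ketene-acetal carbon C8, a strongly asynchronous [4+2] cycloaddition whose polar limit is a vinylogous Mukaiyama–Michael addition followed by collapse onto the silyloxycarbenium ion. The closest known reaction types are Diels–Alder reactions of vinylketene silyl acetals and of 2-silyloxyfurans, and the silyl triflate/amine-promoted intramolecular double Michael reaction of cyclohexenone dienol ethers with tethered enoates; a seven-membered lactone dienolate with a tethered 1,6-acceptor has no direct precedent. Ring A (C5, C4, C3, C2, C1, C10) closes through the two-carbon tether from ring atom C3 to C10 (six-membered, tether exo to the diene), and ring B (C5 to C10) is the cyclohexene made by the cycloaddition itself, formed as a boat bridged by C4–C3–O3. C5 and C10: the lactone ring puts C4 on the inside position of the diene, so C1 can reach C10 only from the exo side, which makes H-5 and CH3-10 cis, and only the diene face syn to the C3–C2 bond can be reached, so the single stereocentre C3 fixes their absolute configuration; C9: suprafacial addition to the E alkene keeps C11 cis to CH3-10; C8 is a bridgehead ketal carbon fixed by the O3 bridge and is erased in step 14. The step needs regioselectivity (C10 to C5 and not to C8, both four atoms from C3), which the polarity match should secure because C5 has the largest HOMO coefficient of the diene and C10 the largest LUMO coefficient of the alkene, and it needs dienolisation of the lactone only, which should hold because the silyl triflate does not activate the nitrile.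

Step 10
Reactants: 15 cycloadduct
Product: 16 saturated bridged silyl ketal nitrile (C6–C7 and C11–C12 single bonds)
Conditions: H2 (1 atm), Pd/C, EtOAc, Et3N (trace), rt
Reagents that add atoms: none
Why: Heterogeneous hydrogenation should saturate the bicyclic C6=C7 alkene and the nitrile-conjugated C11=C12 alkene, creating no stereocentre and leaving nitrile, ester and silyl ketal intact.

Step 11
Reactants: 16 saturated nitrile
Product: 17 aldehyde (C13 = CHO)
Conditions: i-Bu2AlH, toluene, −78 °C; then aqueous KNaC4H4O6 (potassium sodium tartrate)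
Reagents that add atoms: water, O
Why: One hydride adds to the nitrile and work-up hydrolyses the C=N bond to the aldehyde; the α-quaternary ester is too hindered to react at −78 °C.

Step 12
Reactants: 17 aldehyde
Product: 18 terminal alkyne (C13≡C14)
Conditions: MeC(O)C(N2)P(O)(OMe)2, K2CO3, MeOH, 0 °C → rt
Reagents that add atoms: dimethyl (1-diazo-2-oxopropyl)phosphonate, CC(=O)C(=[N+]=[N-])P(=O)(OC)OC
Why: Seyferth–Gilbert homologation in the Ohira–Bestmann variant should convert the aldehyde into the alkyne under mild base.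

Step 13
Reactants: 18 alkyne
Product: 19 bridged silyl ketal with the complete side chain CH2CH2C(=CH2)CH=CH2
Conditions: ethene (1 atm), second-generation Grubbs catalyst (10 mol %), CH2Cl2, 40 °C
Reagents that add atoms: ethene, C=C
Why: Ene–yne cross-metathesis with ethene should turn the terminal alkyne into the 2-substituted buta-1,3-diene (C13(=C16)–C14=C15); no other alkene is present.

Step 14
Reactants: 19 diene
Product: 20 3α-hydroxy-8-oxo acid (5β-H, 9α-H, 10β-CH3, 4α-CH3, 4β-CO2H)
Conditions: Bu4NF, THF, 0 °C → rt; then NH4Cl (aq), pH 4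
Reagents that add atoms: none
Why: Fluoride cleaves the Si–O bond of the ketal and the 2-(trimethylsilyl)ethyl ester (β-elimination); the desilylated bridgehead ketal opens to the C8 ketone and the free 3α-hydroxyl, C3 keeping its configuration because only the O3–C8 bond breaks.

Step 15
Reactants: 20 keto hydroxy acid
Product: 21 (3R,4R,5S,9S,10R)-3-hydroxylabda-8(17),13(16),14-trien-19-oic acid
Conditions: Ph3PCH3Br, KOt-Bu, THF, 0 → 40 °C; then pH 4 buffer
Reagents that add atoms: methyltriphenylphosphonium bromide, C[P+](c1ccccc1)(c1ccccc1)c1ccccc1.[Br-]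
Why: Wittig methylenation of the C8 ketone with excess ylide (carboxylate and alkoxide are tolerated) should give the exocyclic alkene, as is usual for 8-oxolabdanes.

Step 16
Reactants: 21 hydroxy acid
Product: 22 (3R,4R,5S,9S,10R)-3-acetoxylabda-8(17),13(16),14-trien-19-oic acid (target)
Conditions: Ac2O, pyridine, DMAP (cat.), CH2Cl2, rt; then NaHCO3 (aq), acidify
Reagents that add atoms: acetic anhydride, CC(=O)OC(C)=O
Why: DMAP-catalysed acetylation of the 3α-hydroxyl; the mixed anhydride formed at the carboxyl group is hydrolysed on aqueous work-up.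

**Compound list**

1 | geranyl acetate | CC(C)=CCC/C(C)=C/COC(C)=O | starting material
2 | 6,7-epoxygeranyl acetate (racemic oxirane) | CC1(C)OC1CC/C(C)=C/COC(C)=O | intermediate
3 | (2E)-3-methyl-6-oxohex-2-en-1-yl acetate | O=CCC/C(C)=C/COC(C)=O | intermediate
4 | (4S)-4-benzyl-3-propanoyl-1,3-oxazolidin-2-one | CCC(=O)N1[C@@H](Cc2ccccc2)COC1=O | starting material
5 | Z-dibutylboron enolate of 4 (not isolated) | C/C=C(\OB(CCCC)CCCC)N1[C@@H](Cc2ccccc2)COC1=O | intermediate
6 | (4S)-4-benzyl-3-[(2S,3R,6E)-8-acetoxy-3-hydroxy-2,6-dimethyloct-6-enoyl]-1,3-oxazolidin-2-one | C/C(=C\COC(C)=O)CC[C@@H](O)[C@H](C)C(=O)N1[C@@H](Cc2ccccc2)COC1=O | intermediate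
7 | 2-(trimethylsilyl)ethyl (2S,3R,6E)-3,8-dihydroxy-2,6-dimethyloct-6-enoate | C/C(=C\CO)CC[C@@H](O)[C@H](C)C(=O)OCC[Si](C)(C)C | intermediate
8 | trilithium alkoxide–alkoxide–enolate of 7 (not isolated) | C/C(=C\C[O-])CC[C@@H]([O-])/C(C)=C(\[O-])OCC[Si](C)(C)C.[Li+].[Li+].[Li+] | intermediate
9 | 2-(trimethylsilyl)ethyl (2R,3R,6E)-3,8-dihydroxy-2,6-dimethyl-2-(prop-2-en-1-yl)oct-6-enoate | C/C(=C\CO)CC[C@@H](O)[C@@](C)(CC=C)C(=O)OCC[Si](C)(C)C | intermediate
10 | 2-(trimethylsilyl)ethyl (2R,3R,6E)-3-hydroxy-2,6-dimethyl-8-oxo-2-(prop-2-en-1-yl)oct-6-enoate (not isolated) | C/C(=C\C=O)CC[C@@H](O)[C@@](C)(CC=C)C(=O)OCC[Si](C)(C)C | intermediate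
11 | 2-(trimethylsilyl)ethyl (2R,3R,6E,8E)-9-cyano-3-hydroxy-2,6-dimethyl-2-(prop-2-en-1-yl)nona-6,8-dienoate | C/C(=C\C=C\C#N)CC[C@@H](O)[C@@](C)(CC=C)C(=O)OCC[Si](C)(C)C | intermediate
12 | 2-(trimethylsilyl)ethyl (2R,3R,6E,8E)-9-cyano-2,6-dimethyl-3-(prop-2-enoyloxy)-2-(prop-2-en-1-yl)nona-6,8-dienoate | C/C(=C\C=C\C#N)CC[C@@H](OC(=O)C=C)[C@@](C)(CC=C)C(=O)OCC[Si](C)(C)C | intermediate
13 | 2-(trimethylsilyl)ethyl (6R,7R)-7-[(3E,5E)-6-cyano-3-methylhexa-3,5-dien-1-yl]-6-methyl-2-oxo-2,5,6,7-tetrahydrooxepine-6-carboxylate (lactone O3–C8(=O)–C7=C6–C5–C4–C3) | C/C(=C\C=C\C#N)CC[C@H]1OC(=O)C=CC[C@@]1(C)C(=O)OCC[Si](C)(C)C | intermediate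
14 | 2-(trimethylsilyl)ethyl (6R,7R)-2-[(tert-butyldimethylsilyl)oxy]-7-[(3E,5E)-6-cyano-3-methylhexa-3,5-dien-1-yl]-6-methyl-6,7-dihydrooxepine-6-carboxylate (not isolated) | C/C(=C\C=C\C#N)CC[C@H]1OC(O[Si](C)(C)C(C)(C)C)=CC=C[C@@]1(C)C(=O)OCC[Si](C)(C)C | intermediate
15 | bridged silyl ketal cycloadduct: cis-fused rings A and B, C6=C7, O3 bonded to C8, 8-OTBS, 9β-[(E)-2-cyanoethenyl], 10β-CH3, 5β-H, 4α-CH3, 4β-CO2CH2CH2SiMe3 | N#C/C=C/[C@H]1[C@@]3(O[Si](C)(C)C(C)(C)C)C=C[C@H]2[C@]1(C)CC[C@@H](O3)[C@]2(C)C(=O)OCC[Si](C)(C)C | intermediate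
16 | as 15 with C6–C7 and C11–C12 saturated (9β-CH2CH2CN) | N#CCC[C@H]1[C@@]3(O[Si](C)(C)C(C)(C)C)CC[C@H]2[C@]1(C)CC[C@@H](O3)[C@]2(C)C(=O)OCC[Si](C)(C)C | intermediate
17 | as 16 with 9β-CH2CH2CHO | O=CCC[C@H]1[C@@]3(O[Si](C)(C)C(C)(C)C)CC[C@H]2[C@]1(C)CC[C@@H](O3)[C@]2(C)C(=O)OCC[Si](C)(C)C | intermediate
18 | as 16 with 9β-CH2CH2C≡CH | C#CCC[C@H]1[C@@]3(O[Si](C)(C)C(C)(C)C)CC[C@H]2[C@]1(C)CC[C@@H](O3)[C@]2(C)C(=O)OCC[Si](C)(C)C | intermediate
19 | as 16 with 9β-CH2CH2C(=CH2)CH=CH2 | C=CC(=C)CC[C@H]1[C@@]3(O[Si](C)(C)C(C)(C)C)CC[C@H]2[C@]1(C)CC[C@@H](O3)[C@]2(C)C(=O)OCC[Si](C)(C)C | intermediate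
20 | 3α-hydroxy-8-oxo-17-norlabda-13(16),14-dien-19-oic acid, cis-fused (5β-H, 9α-H, 10β-CH3) | C=CC(=C)CC[C@H]1C(=O)CC[C@H]2[C@]1(C)CC[C@@H](O)[C@]2(C)C(=O)O | intermediate
21 | (3R,4R,5S,9S,10R)-3-hydroxylabda-8(17),13(16),14-trien-19-oic acid | C=CC(=C)CC[C@H]1C(=C)CC[C@H]2[C@]1(C)CC[C@@H](O)[C@]2(C)C(=O)O | intermediate
22 | (3R,4R,5S,9S,10R)-3-acetoxylabda-8(17),13(16),14-trien-19-oic acid | C=CC(=C)CC[C@H]1C(=C)CC[C@H]2[C@]1(C)CC[C@@H](OC(C)=O)[C@]2(C)C(=O)O | target

Total steps: 16. Longest linear sequence: 16 steps (from geranyl acetate 1).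

**Steps most likely to fail, with fallbacks**

1. Step 9 (labelled new method). What may go wrong: incomplete or unselective γ-deprotonation of the silyl-activated lactone; hydrolytic loss of the ketene acetal before a slow cycloaddition onto the trisubstituted, only vinylogously activated alkene; bonding of C10 to the acetal carbon C8 instead of C5. Fallback by known chemistry (thermal intramolecular Diels–Alder reaction of an acyclic 1-silyloxy-1,7,9-decatriene with an all-carbon tether), setting out from 11: cross-metathesis of the allyl group with crotonaldehyde (second-generation Hoveyda–Grubbs catalyst) would give the E enal F1. TBSOTf/Et3N would silylate O3 and convert the enal into the (1E,3E)-1-silyloxydiene, and heating in toluene would form the same two bonds to give the bis-silyl cycloadduct F2. Here ring fusion and facial sense are not enforced, so the cis-fused isomer would have to be separated from its isomers. Hydrogenation as in step 10 would give the saturated nitrile F3, i-Bu2AlH the aldehyde F4, the Ohira–Bestmann reagent the alkyne F5 and ene–yne metathesis with ethene the diene F6. Bu4NF would then give the 3α,8α-dihydroxy acid F7, and oxidation of the less hindered C8 carbinol (TEMPO, PhI(OAc)2) would return to the route at 20.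

2. Step 5. What may go wrong: incomplete enolisation or retro-aldol cleavage of the tris-lithiated species, competing O-allylation of the remote alkoxide, or erosion of facial control at the tetrasubstituted enolate. Fallback, setting out from 6: transacylation with lithium prop-2-en-1-olate would give the allyl ester F8. Its chelated lithium enolate (LiN(i-Pr)2, then Me3SiCl, −78 °C → rt) would undergo an Ireland–Claisen rearrangement that delivers the allyl group intramolecularly to the same enolate face, giving the acid F9. Esterification with 2-(trimethylsilyl)ethyl 2,2,2-trichloroacetimidate (toluene, heat) would return to the route at 9.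

3. Step 15. What may go wrong: enolisation of the C8 ketone toward C9 by the basic ylide with epimerisation of C9, and slow methylenation of a hindered ketone that carries two anionic groups. Fallback, setting out from 19: mild acid (AcOH/THF/H2O) would hydrolyse only the silyl ketal to the keto alcohol ester F10, Ac2O/pyridine/DMAP would give the keto acetate F11, and the non-basic Takai–Lombardo reagent (Zn, CH2Br2, TiCl4) would give the methylene acetate ester F12. Bu4NF would then cleave the 2-(trimethylsilyl)ethyl ester and return to the route at 22.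

**Further compounds**

F1 | step 9 | 2-(trimethylsilyl)ethyl (2R,3R,6E,8E)-9-cyano-3-hydroxy-2,6-dimethyl-2-[(2E)-4-oxobut-2-en-1-yl]nona-6,8-dienoate | C/C(=C\C=C\C#N)CC[C@@H](O)[C@@](C)(C/C=C/C=O)C(=O)OCC[Si](C)(C)C
F2 | step 9 | cis-fused cycloadduct with C6=C7, 3α-OTBS, 8α-OTBS, 9β-[(E)-2-cyanoethenyl] | N#C/C=C/[C@H]1[C@H](O[Si](C)(C)C(C)(C)C)C=C[C@H]2[C@]1(C)CC[C@@H](O[Si](C)(C)C(C)(C)C)[C@]2(C)C(=O)OCC[Si](C)(C)C
F3 | step 9 | saturated nitrile (3α,8α-bis-OTBS, 9β-CH2CH2CN) | N#CCC[C@H]1[C@H](O[Si](C)(C)C(C)(C)C)CC[C@H]2[C@]1(C)CC[C@@H](O[Si](C)(C)C(C)(C)C)[C@]2(C)C(=O)OCC[Si](C)(C)C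
F4 | step 9 | aldehyde (9β-CH2CH2CHO) | O=CCC[C@H]1[C@H](O[Si](C)(C)C(C)(C)C)CC[C@H]2[C@]1(C)CC[C@@H](O[Si](C)(C)C(C)(C)C)[C@]2(C)C(=O)OCC[Si](C)(C)C
F5 | step 9 | alkyne (9β-CH2CH2C≡CH) | C#CCC[C@H]1[C@H](O[Si](C)(C)C(C)(C)C)CC[C@H]2[C@]1(C)CC[C@@H](O[Si](C)(C)C(C)(C)C)[C@]2(C)C(=O)OCC[Si](C)(C)C
F6 | step 9 | diene (3α,8α-bis-OTBS, complete side chain) | C=CC(=C)CC[C@H]1[C@H](O[Si](C)(C)C(C)(C)C)CC[C@H]2[C@]1(C)CC[C@@H](O[Si](C)(C)C(C)(C)C)[C@]2(C)C(=O)OCC[Si](C)(C)C
F7 | step 9 | 3α,8α-dihydroxy-17-norlabda-13(16),14-dien-19-oic acid (cis-fused) | C=CC(=C)CC[C@H]1[C@H](O)CC[C@H]2[C@]1(C)CC[C@@H](O)[C@]2(C)C(=O)O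
F8 | step 5 | prop-2-en-1-yl (2S,3R,6E)-3,8-dihydroxy-2,6-dimethyloct-6-enoate | C/C(=C\CO)CC[C@@H](O)[C@H](C)C(=O)OCC=C
F9 | step 5 | (2R,3R,6E)-3,8-dihydroxy-2,6-dimethyl-2-(prop-2-en-1-yl)oct-6-enoic acid | C/C(=C\CO)CC[C@@H](O)[C@@](C)(CC=C)C(=O)O
F10 | step 15 | 2-(trimethylsilyl)ethyl ester of 20 | C=CC(=C)CC[C@H]1C(=O)CC[C@H]2[C@]1(C)CC[C@@H](O)[C@]2(C)C(=O)OCC[Si](C)(C)C
F11 | step 15 | 3-O-acetate of F10 | C=CC(=C)CC[C@H]1C(=O)CC[C@H]2[C@]1(C)CC[C@@H](OC(C)=O)[C@]2(C)C(=O)OCC[Si](C)(C)C
F12 | step 15 | 2-(trimethylsilyl)ethyl ester of 22 | C=CC(=C)CC[C@H]1C(=C)CC[C@H]2[C@]1(C)CC[C@@H](OC(C)=O)[C@]2(C)C(=O)OCC[Si](C)(C)C
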